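## Retrosynthetic overview

1. Carbons are numbered from the acid (C1 = CO2H, C2–C7 triene, C8–C13 stereo-array, C15 = aryl ketone). C5–C6 (Suzuki): the all-E triene acid comes from (2E,4E)-5-bromopentadienoic acid (C1–C5, carved out of a ring-opened pyridine) and an E-alkenyl boronate (C6–C15).
2. C8–C9: a catalytic asymmetric boryl-crotylation of the C9 aldehyde (stored as a lactol) sets C8, C9 and the C6=C7 alkenyl boronate in one step.
3. C13–C14 (key step): a reagent-controlled mono-aldol of 4'-nitroacetophenone on C2-symmetric (2R,4R)-2,4-dimethylpentanedial makes the two identical ends different and masks the untouched CHO as a lactol.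
4. The dialdehyde comes from penta-1,4-diene by two-directional Zr-catalysed carboalumination (sets C10 and C12), then Swern oxidation.
5. Rings: none is built for the target (the benzene ring is bought). The only ring formed is the temporary lactol (step 3, reopened in step 5); the pyridine ring is opened in step 7.

**Assumption:** the facial senses of the three chiral reagents are taken as usually quoted ((−)-(NMI)2ZrCl2 gives (R)-2-methylalkyl alanes, (−)-Ipc2BCl from (+)-α-pinene sends a methyl-ketone enolate to the aldehyde Re face, (R)-TRIP sends an allylboronate to the aldehyde Re face); these are recalled, not verified, and if a test run shows the opposite for one of them its mirror-image form is used.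

The target is 8R,9S,10R,12R,13R: 8,9-anti, 9,10-syn, 10,12-anti, 12,13-syn, so the C9–C13 array is locally C2-symmetric.

## Route

Step 1
Reactants: 1 penta-1,4-diene
Product: 3 (2R,4R)-2,4-dimethylpentane-1,5-diol, via bis-alane 2 (not isolated)
Conditions: Me3Al (5 equiv), (−)-(NMI)2ZrCl2 [(−)-bis(1-neomenthylindenyl)zirconium dichloride] (5 mol%), methylaluminoxane (MeAlO)n (0.5 equiv), CH2Cl2, 0 °C → rt, 24 h; then O2, 0 °C → rt; aq. HCl
Reagents that add atoms: trimethylaluminium, C[Al](C)C; dioxygen, O=O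
Why: Two-directional Zr-catalysed asymmetric carboalumination (ZACA reaction): each terminal alkene inserts into the chiral Zr–Me species on the face chosen by the neomenthylindenyl ligands to set C10 and C12 (both R), O2 then oxidises the C–Al bonds without touching the stereocentres, and doing the insertion twice on one molecule channels the minor-sense insertion into the meso diol (about 15–20%, removed by chromatography here or as diastereomers after step 5) so the C2-symmetric diol has high ee.

Step 2
Reactants: 3 (2R,4R)-2,4-dimethylpentane-1,5-diol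
Product: 5 (2R,4R)-2,4-dimethylpentanedial, via alkoxysulfonium salt 4 (not isolated)
Conditions: (COCl)2 (3 equiv), DMSO (6 equiv), CH2Cl2, −78 °C; then i-Pr2NEt (8 equiv), −78 → −30 °C; cold non-aqueous work-up, used at once
Reagents that add atoms: none
Why: Swern oxidation: both hydroxyls become alkoxysulfonium ions before any base is present, so no hydroxy aldehyde (and hence no lactol or lactone) can form, and the hindered base at low temperature leaves the two α-stereocentres intact.

Step 3
Reactants: 5 (2R,4R)-2,4-dimethylpentanedial (2.0 equiv); 6 4'-nitroacetophenone (1.0 equiv)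
Product: 10 2-[(2R,3R,5R)-6-hydroxy-3,5-dimethyloxan-2-yl]-1-(4-nitrophenyl)ethan-1-one (lactol; both anomers), via boron enolate 7 (not isolated), via boron aldolate 8 (not isolated), via hydroxy aldehyde 9 (not isolated)
Conditions: (−)-Ipc2BCl (1.3 equiv) premixed with Et3N (1.5 equiv), CH2Cl2; 6 added at −78 °C, then 0 °C, 1 h; cannulated into 5, −78 → −20 °C, 14 h; MeOH, pH 7 buffer, 30% H2O2, 0 °C
Reagents that add atoms: none
Why: Paterson-type boron aldol reaction used as the symmetry-breaking key step: the two formyl groups of C2-symmetric 5 are homotopic so attack at either gives the same compound, the Ipc ligands steer the enolate to the aldehyde Re face (the face also preferred by the Felkin–Anh model for the α-methyl centre) to set C13 as R (12,13-syn), the twofold excess of 5 holds double aldol to a statistical minimum, and on work-up the freed δ-hydroxy aldehyde 9 closes to the lactol, leaving the two chain ends chemically different with the second formyl group masked.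

Step 4
Reactants: 11 2,2'-methylenebis(4,4,5,5-tetramethyl-1,3,2-dioxaborolane); 12 allyl bromide
Product: 14 2,2'-(but-3-ene-1,1-diyl)bis(4,4,5,5-tetramethyl-1,3,2-dioxaborolane), via lithiated diborylmethane 13 (not isolated)
Conditions: LiTMP (lithium 2,2,6,6-tetramethylpiperidide, 1.05 equiv), THF, 0 °C, 15 min; then 12 (1.2 equiv), 0 °C → rt
Reagents that add atoms: none
Why: Alkylation of an α,α-diboryl carbanion: the two boron atoms acidify the methylene so LiTMP deprotonates it cleanly and the stabilised anion displaces bromide from allyl bromide (SN2); no stereocentre is formed.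

Step 5
Reactants: 10 2-[(2R,3R,5R)-6-hydroxy-3,5-dimethyloxan-2-yl]-1-(4-nitrophenyl)ethan-1-one (lactol); 14 2,2'-(but-3-ene-1,1-diyl)bis(4,4,5,5-tetramethyl-1,3,2-dioxaborolane) (1.5 equiv)
Product: 17 (3R,4R,6R,7S,8R,9E)-3,7-dihydroxy-4,6,8-trimethyl-1-(4-nitrophenyl)-10-(4,4,5,5-tetramethyl-1,3,2-dioxaborolan-2-yl)dec-9-en-1-one, via crotyl diboronate 15 (not isolated), via borate ester 16 (not isolated)
Conditions: [Pd(μ-Br)(P(t-Bu)3)]2 (2.5 mol%), (R)-TRIP [(R)-3,3'-bis(2,4,6-triisopropylphenyl)-1,1'-binaphthyl-2,2'-diyl hydrogen phosphate] (10 mol%), 4 Å MS, toluene, rt, 36 h; aq. NaHCO3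
Reagents that add atoms: none
Why: Pd–H alkene transposition (14 → 15) followed by chiral-phosphoric-acid-catalysed allylboration of the lactol, which reacts through the small equilibrium share of its ring-opened tautomer (the hydroxy aldehyde 9 that closed to 10 in step 3): in the closed chair transition state the E-crotyl geometry gives the 8,9-anti relationship, the α-Bpin group sits equatorial and becomes the E-alkenyl boronate, and (R)-TRIP directs attack to the aldehyde Re face (again the Felkin face) to set C9 as S and C8 as R, while the aryl ketone is too unreactive to compete.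

Step 6
Reactants: 17 (3R,4R,6R,7S,8R,9E)-3,7-dihydroxy-4,6,8-trimethyl-1-(4-nitrophenyl)-10-(4,4,5,5-tetramethyl-1,3,2-dioxaborolan-2-yl)dec-9-en-1-one
Product: 18 (3R,4R,6R,7S,8R,9E)-1-(4-aminophenyl)-3,7-dihydroxy-4,6,8-trimethyl-10-(4,4,5,5-tetramethyl-1,3,2-dioxaborolan-2-yl)dec-9-en-1-one
Conditions: Fe powder (5 equiv), NH4Cl (5 equiv), EtOH/H2O 4:1, 60 °C, 1 h
Reagents that add atoms: none
Why: Béchamp-type iron reduction: electron transfer from iron in buffered aqueous ethanol reduces only the nitro group to the aniline and leaves the ketone, the alkenyl boronate and all stereocentres untouched.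

Step 7
Reactants: 19 pyridine–sulfur trioxide complex (pyridinium-1-sulfonate)
Product: 20 potassium (1E,3E)-5-oxopenta-1,3-dien-1-olate (glutaconaldehyde potassium salt)
Conditions: KOH (4 equiv), H2O, −20 °C → 20 °C, then 40 °C, 1 h; filter, recrystallise from MeOH
Reagents that add atoms: potassium hydroxide, [K+].[OH-]; water, O
Why: Ring opening of an N-activated pyridinium (Zincke-type): hydroxide adds at C2 of the N-sulfonated ring, the 1,2-dihydropyridine opens electrocyclically and the N-sulfonyl imine is hydrolysed, which destroys the aromatic ring and delivers the five contiguous sp2 carbons C1–C5 as a stable enolate salt.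

Step 8
Reactants: 20 potassium (1E,3E)-5-oxopenta-1,3-dien-1-olate
Product: 21 (2E,4E)-5-bromopenta-2,4-dienal
Conditions: PPh3 (1.1 equiv), Br2 (1.1 equiv), CH2Cl2, 0 °C; then 20, 0 °C → rt; then I2 (2 mol%), rt, 30 min
Reagents that add atoms: bromine, BrBr
Why: Deoxybromination of a vinylogous carboxylate with Ph3PBr2 (Appel-type addition–elimination at the enolate oxygen) gives the ω-bromo dienal, and the catalytic iodine equilibrates any 4Z isomer to the thermodynamically preferred 2E,4E isomer.

Step 9
Reactants: 21 (2E,4E)-5-bromopenta-2,4-dienal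
Product: 22 (2E,4E)-5-bromopenta-2,4-dienoic acid
Conditions: NaClO2 (3 equiv), NaH2PO4 (3 equiv), 2-methylbut-2-ene (10 equiv), t-BuOH/H2O, 0 °C → rt
Reagents that add atoms: sodium chlorite, [Na+].[O-]Cl=O
Why: Pinnick oxidation: chlorous acid oxidises the enal to the acid under buffered conditions while 2-methylbut-2-ene scavenges HOCl, so the bromodiene geometry is preserved.

Step 10
Reactants: 18 (3R,4R,6R,7S,8R,9E)-1-(4-aminophenyl)-3,7-dihydroxy-4,6,8-trimethyl-10-(4,4,5,5-tetramethyl-1,3,2-dioxaborolan-2-yl)dec-9-en-1-one; 22 (2E,4E)-5-bromopenta-2,4-dienoic acid (1.2 equiv)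
Product: 23 mohangic acid F, (2E,4E,6E,8R,9S,10R,12R,13R)-15-(4-aminophenyl)-9,13-dihydroxy-8,10,12-trimethyl-15-oxopentadeca-2,4,6-trienoic acid
Conditions: Pd(OAc)2 (5 mol%), SPhos (2-dicyclohexylphosphino-2',6'-dimethoxybiphenyl, 10 mol%), K3PO4 (4 equiv), THF/H2O 10:1, degassed, dark, 25 °C; NaH2PO4 to pH 5
Reagents that add atoms: none
Why: Suzuki–Miyaura coupling of an E-alkenyl boronate with an E,E-bromodienoate (as its carboxylate) proceeds with retention at both partners to form the C5–C6 bond and the all-E triene, and the mild phosphate base at room temperature tolerates the free amine, both alcohols and the β-hydroxy ketone.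

## Compound list

1 | penta-1,4-diene | C=CCC=C | starting material
2 | (2R,4R)-1,5-bis(dimethylalumanyl)-2,4-dimethylpentane (bis-alane) | C[Al](C)C[C@H](C)C[C@@H](C)C[Al](C)C | intermediate
3 | (2R,4R)-2,4-dimethylpentane-1,5-diol | OC[C@H](C)C[C@@H](C)CO | intermediate
4 | bis(dimethylsulfonio-oxy) derivative of 3, dichloride (alkoxysulfonium salt) | C[S+](C)OC[C@H](C)C[C@@H](C)CO[S+](C)C.[Cl-].[Cl-] | intermediate
5 | (2R,4R)-2,4-dimethylpentanedial | O=C[C@H](C)C[C@@H](C)C=O | intermediate
6 | 1-(4-nitrophenyl)ethan-1-one (4'-nitroacetophenone) | CC(=O)c1ccc(cc1)[N+](=O)[O-] | starting material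
7 | 1-(4-nitrophenyl)ethenyl diisopinocampheylborinate (boron enolate) | C=C(OB([C@@H]1C[C@@H]2C[C@H]([C@H]1C)C2(C)C)[C@@H]1C[C@@H]2C[C@H]([C@H]1C)C2(C)C)c1ccc(cc1)[N+](=O)[O-] | intermediate
8 | (2R,4R,5R)-5-[(diisopinocampheylboranyl)oxy]-2,4-dimethyl-7-(4-nitrophenyl)-7-oxoheptanal (boron aldolate) | O=C[C@H](C)C[C@@H](C)[C@@H](CC(=O)c1ccc(cc1)[N+](=O)[O-])OB([C@@H]1C[C@@H]2C[C@H]([C@H]1C)C2(C)C)[C@@H]1C[C@@H]2C[C@H]([C@H]1C)C2(C)C | intermediate
9 | (2R,4R,5R)-5-hydroxy-2,4-dimethyl-7-(4-nitrophenyl)-7-oxoheptanal (hydroxy aldehyde; open-chain tautomer of 10) | O=C[C@H](C)C[C@@H](C)[C@H](O)CC(=O)c1ccc(cc1)[N+](=O)[O-] | intermediate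
10 | 2-[(2R,3R,5R)-6-hydroxy-3,5-dimethyloxan-2-yl]-1-(4-nitrophenyl)ethan-1-one (lactol, both anomers) | OC1[C@H](C)C[C@@H](C)[C@@H](CC(=O)c2ccc(cc2)[N+](=O)[O-])O1 | intermediate
11 | 2,2'-methylenebis(4,4,5,5-tetramethyl-1,3,2-dioxaborolane) | CC1(C)OB(CB2OC(C)(C)C(C)(C)O2)OC1(C)C | starting material
12 | allyl bromide (3-bromoprop-1-ene) | C=CCBr | starting material
13 | lithium bis(4,4,5,5-tetramethyl-1,3,2-dioxaborolan-2-yl)methanide | [Li]C(B1OC(C)(C)C(C)(C)O1)B1OC(C)(C)C(C)(C)O1 | intermediate
14 | 2,2'-(but-3-ene-1,1-diyl)bis(4,4,5,5-tetramethyl-1,3,2-dioxaborolane) | C=CCC(B1OC(C)(C)C(C)(C)O1)B1OC(C)(C)C(C)(C)O1 | intermediate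
15 | 2,2'-[(2E)-but-2-ene-1,1-diyl]bis(4,4,5,5-tetramethyl-1,3,2-dioxaborolane) | C/C=C/C(B1OC(C)(C)C(C)(C)O1)B1OC(C)(C)C(C)(C)O1 | intermediate
16 | 7-O-(pinacolboryl) borate ester of 17 | CC1(C)OB(/C=C/[C@@H](C)[C@@H](OB2OC(C)(C)C(C)(C)O2)[C@H](C)C[C@@H](C)[C@H](O)CC(=O)c3ccc(cc3)[N+](=O)[O-])OC1(C)C | intermediate
17 | (3R,4R,6R,7S,8R,9E)-3,7-dihydroxy-4,6,8-trimethyl-1-(4-nitrophenyl)-10-(4,4,5,5-tetramethyl-1,3,2-dioxaborolan-2-yl)dec-9-en-1-one | CC1(C)OB(/C=C/[C@@H](C)[C@@H](O)[C@H](C)C[C@@H](C)[C@H](O)CC(=O)c2ccc(cc2)[N+](=O)[O-])OC1(C)C | intermediate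
18 | (3R,4R,6R,7S,8R,9E)-1-(4-aminophenyl)-3,7-dihydroxy-4,6,8-trimethyl-10-(4,4,5,5-tetramethyl-1,3,2-dioxaborolan-2-yl)dec-9-en-1-one | CC1(C)OB(/C=C/[C@@H](C)[C@@H](O)[C@H](C)C[C@@H](C)[C@H](O)CC(=O)c2ccc(N)cc2)OC1(C)C | intermediate
19 | pyridinium-1-sulfonate (pyridine–sulfur trioxide complex) | [O-]S(=O)(=O)[n+]1ccccc1 | starting material
20 | potassium (1E,3E)-5-oxopenta-1,3-dien-1-olate | [K+].[O-]/C=C/C=C/C=O | intermediate
21 | (2E,4E)-5-bromopenta-2,4-dienal | O=C/C=C/C=C/Br | intermediate
22 | (2E,4E)-5-bromopenta-2,4-dienoic acid | OC(=O)/C=C/C=C/Br | intermediate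
23 | mohangic acid F | C[C@H](/C=C/C=C/C=C/C(=O)O)[C@@H](O)[C@H](C)C[C@@H](C)[C@H](O)CC(=O)c1ccc(N)cc1 | target

## Step count and risks

Total steps: 10 (main line plus step 4 and steps 7–9 as side branches). Longest linear sequence: 6 steps (1 → 2 → 3 → 5 → 6 → 10).

**Step 3 (most likely to fail).** The mono/bis-aldol ratio is only statistical (about 6:1 with 2 equiv of 5). Reagent control for methyl-ketone Ipc enolates is moderate (roughly 9:1 expected at C13 in the matched case). Ipc2BCl can also reduce the aryl ketone if enolisation is slow, and 5 is fragile.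
Fallback, setting out from 3 and returning at 10: the ends are differentiated with a protecting group instead. Monosilylation of 3 (NaH 1.0 equiv, TBSCl 1.0 equiv, THF) gives (2R,4R)-5-[(tert-butyldimethylsilyl)oxy]-2,4-dimethylpentan-1-ol F1. Dess–Martin oxidation gives (2R,4R)-5-[(tert-butyldimethylsilyl)oxy]-2,4-dimethylpentanal F2. The same (−)-Ipc2BCl aldol with 6, now 1:1, gives (3R,4R,6R)-7-[(tert-butyldimethylsilyl)oxy]-3-hydroxy-4,6-dimethyl-1-(4-nitrophenyl)heptan-1-one F3. HF·pyridine gives (3R,4R,6R)-3,7-dihydroxy-4,6-dimethyl-1-(4-nitrophenyl)heptan-1-one F4. TEMPO (cat.)/PhI(OAc)2 (1.05 equiv, 0 °C, stopped as soon as F4 is consumed so that the lactol is not carried on to the lactone) oxidises only the primary alcohol, and the resulting 9 closes to 10.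

**Step 5.** The lactol supplies only a low concentration of free aldehyde. The transposition catalyst must keep pace with the allylboration without isomerising 15 further, and E/anti selectivity relies on the phosphoric acid.
Fallback, setting out from 10 and returning at 17: C–C bond formation and boron installation are separated. (R)-TRIP-catalysed crotylboration of 10 with commercial (E)-crotylboronic acid pinacol ester gives the anti,syn homoallylic alcohol (3R,4R,6R,7S,8R)-3,7-dihydroxy-4,6,8-trimethyl-1-(4-nitrophenyl)dec-9-en-1-one F5. Cross-metathesis of its terminal alkene with vinylboronic acid pinacol ester (second-generation Hoveyda–Grubbs catalyst, CH2Cl2, 40 °C) gives 17.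

**Step 10.** Both partners are fully unprotected, so risks are retro-aldol or dehydration under base, protodeboronation, poor behaviour of the carboxylate partner, and isolation of a light-sensitive amino acid.
Fallback, setting out from 22 and 18 and returning at 23: the acid is masked as a fluoride-labile ester. Steglich esterification of 22 (2-(trimethylsilyl)ethanol, DCC, DMAP) gives 2-(trimethylsilyl)ethyl (2E,4E)-5-bromopenta-2,4-dienoate F6. Suzuki coupling with 18 under the step-10 catalyst gives the 2-(trimethylsilyl)ethyl ester of mohangic acid F F7, now a neutral compound that can be chromatographed. TASF [tris(dimethylamino)sulfonium difluorotrimethylsilicate], DMF, 0 °C then releases 23 without aqueous base.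

## Further compounds

F1 | step 3 | (2R,4R)-5-[(tert-butyldimethylsilyl)oxy]-2,4-dimethylpentan-1-ol | CC(C)(C)[Si](C)(C)OC[C@H](C)C[C@@H](C)CO
F2 | step 3 | (2R,4R)-5-[(tert-butyldimethylsilyl)oxy]-2,4-dimethylpentanal | CC(C)(C)[Si](C)(C)OC[C@H](C)C[C@@H](C)C=O
F3 | step 3 | (3R,4R,6R)-7-[(tert-butyldimethylsilyl)oxy]-3-hydroxy-4,6-dimethyl-1-(4-nitrophenyl)heptan-1-one | CC(C)(C)[Si](C)(C)OC[C@H](C)C[C@@H](C)[C@H](O)CC(=O)c1ccc(cc1)[N+](=O)[O-]
F4 | step 3 | (3R,4R,6R)-3,7-dihydroxy-4,6-dimethyl-1-(4-nitrophenyl)heptan-1-one | OC[C@H](C)C[C@@H](C)[C@H](O)CC(=O)c1ccc(cc1)[N+](=O)[O-]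
F5 | step 5 | (3R,4R,6R,7S,8R)-3,7-dihydroxy-4,6,8-trimethyl-1-(4-nitrophenyl)dec-9-en-1-one | C=C[C@@H](C)[C@@H](O)[C@H](C)C[C@@H](C)[C@H](O)CC(=O)c1ccc(cc1)[N+](=O)[O-]
F6 | step 10 | 2-(trimethylsilyl)ethyl (2E,4E)-5-bromopenta-2,4-dienoate | C[Si](C)(C)CCOC(=O)/C=C/C=C/Br
F7 | step 10 | 2-(trimethylsilyl)ethyl ester of mohangic acid F | C[C@H](/C=C/C=C/C=C/C(=O)OCC[Si](C)(C)C)[C@@H](O)[C@H](C)C[C@@H](C)[C@H](O)CC(=O)c1ccc(N)cc1
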